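## Retrosynthetic overview

1. Target 13 ⇒ prenyl ketone 12: the tertiary allylic hydroperoxide and the E-enone are unmasked last by a Schenck ene reaction with singlet oxygen.
2. 12 ⇒ enal 9 + prenyl carbonate 11 (key C–C bond, side-chain C(=O)–CH2): the aldehyde carbon of 9 reacts as an acyl anion (Breslow intermediate) with the electrophilic CH2 terminus of a π-prenyl-palladium species.
3. 9 ⇒ 6: the isopropenyl methyl is oxidised by ene chlorination (7) and N-oxide oxidation.
4. 6 ⇒ (R)-carvone 1 + isovaleric acid 2: α′-acyloxylation, 1,2-reduction, OH-directed epoxidation, re-oxidation. This detour gives the oxirane cis to the side chain; direct alkaline H2O2 epoxidation of carvone gives the trans isomer.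
5. Rings: the carbocycle comes intact from (R)-carvone, which also supplies the side-chain-bearing stereocentre. The oxirane is the only ring formed (step 3), before any side-chain work.

Assumption: catalyst-bound species (vanadate ester, Breslow intermediate, π-allyl-Pd) are described in the Why lines and not numbered; only stoichiometric intermediates are numbered.

## Route

Step 1
Reactants: 1 (R)-(−)-carvone; 2 3-methylbutanoic acid (isovaleric acid)
Product: 3 (1S,6S)-3-methyl-2-oxo-6-(prop-1-en-2-yl)cyclohex-3-en-1-yl 3-methylbutanoate (trans-6-isovaleryloxycarvone)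
Conditions: Mn(OAc)3·2H2O (3 equiv), 2 (10 equiv), benzene, reflux, Dean–Stark
Reagents that add atoms: none
Why: Mn(III)-mediated α′-acyloxylation of an enone (Mn(III) enolate, α′-keto radical, carboxylate ligand transfer, with excess 2 exchanging the acetate ligands and AcOH removed azeotropically) is regioselective for C6–H, and the C–O bond is expected to form anti to the neighbouring isopropenyl group to give the trans (diequatorial, also thermodynamic) ester, the cis epimer being removed by chromatography or equilibrated with catalytic DBU.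

Step 2
Reactants: 3 (1S,6S)-3-methyl-2-oxo-6-(prop-1-en-2-yl)cyclohex-3-en-1-yl 3-methylbutanoate
Product: 4 (1S,2S,6S)-2-hydroxy-3-methyl-6-(prop-1-en-2-yl)cyclohex-3-en-1-yl 3-methylbutanoate (OH cis to isopropenyl, trans to the ester)
Conditions: NaBH4, CeCl3·7H2O, MeOH, −78 to −20 °C; AcOH quench
Reagents that add atoms: none
Why: Luche 1,2-reduction, in which the small hydride attacks the Ce-activated carbonyl axially to give the equatorial alcohol cis to the isopropenyl group (as in carvone to cis-carveol) and trans to the ester, while low temperature and an acidic quench suppress 1,2-acyl migration.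

Step 3
Reactants: 4 (1S,2S,6S)-2-hydroxy-3-methyl-6-(prop-1-en-2-yl)cyclohex-3-en-1-yl 3-methylbutanoate
Product: 5 (1R,2R,3S,4S,6S)-2-hydroxy-1-methyl-4-(prop-1-en-2-yl)-7-oxabicyclo[4.1.0]heptan-3-yl 3-methylbutanoate (oxirane cis to OH and isopropenyl, trans to the ester)
Conditions: VO(acac)2 (2 mol%), t-BuOOH (1.3 equiv, decane), CH2Cl2, 0 °C to rt
Reagents that add atoms: tert-butyl hydroperoxide CC(C)(C)OO
Why: Vanadium-catalysed hydroxyl-directed epoxidation, in which the allylic vanadate ester delivers oxygen to the ring alkene on the face of the OH (setting both oxirane carbons cis to the OH and hence cis to the isopropenyl group) and leaves the non-allylic isopropenyl alkene untouched.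

Step 4
Reactants: 5 (1R,2R,3S,4S,6S)-2-hydroxy-1-methyl-4-(prop-1-en-2-yl)-7-oxabicyclo[4.1.0]heptan-3-yl 3-methylbutanoate
Product: 6 (1S,3S,4S,6S)-1-methyl-2-oxo-4-(prop-1-en-2-yl)-7-oxabicyclo[4.1.0]heptan-3-yl 3-methylbutanoate
Conditions: Dess–Martin periodinane (1.3 equiv), pyridine, CH2Cl2, 0 °C to rt
Reagents that add atoms: none
Why: Dess–Martin oxidation of the secondary alcohol under buffered conditions returns the ketone without opening the oxirane or epimerising the α-acyloxy centre, which already sits in its more stable trans arrangement.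

Step 5
Reactants: 6 (1S,3S,4S,6S)-1-methyl-2-oxo-4-(prop-1-en-2-yl)-7-oxabicyclo[4.1.0]heptan-3-yl 3-methylbutanoate
Product: 7 (1S,3S,4S,6S)-4-(3-chloroprop-1-en-2-yl)-1-methyl-2-oxo-7-oxabicyclo[4.1.0]heptan-3-yl 3-methylbutanoate
Conditions: Ca(OCl)2, CO2 (dry ice), CH2Cl2/H2O, 0 °C
Reagents that add atoms: calcium hypochlorite [Ca+2].[O-]Cl.[O-]Cl
Why: Ene-type allylic chlorination with HOCl generated in situ (the conditions that turn carvone into 10-chlorocarvone), in which Cl+ adds to the terminal CH2 and a methyl proton is lost to give the 2-substituted allyl chloride, the isopropenyl group being the only nucleophilic alkene in 6.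

Step 6
Reactants: 7 (1S,3S,4S,6S)-4-(3-chloroprop-1-en-2-yl)-1-methyl-2-oxo-7-oxabicyclo[4.1.0]heptan-3-yl 3-methylbutanoate
Product: 9 (1S,3S,4S,6S)-1-methyl-2-oxo-4-(3-oxoprop-1-en-2-yl)-7-oxabicyclo[4.1.0]heptan-3-yl 3-methylbutanoate, via N-alkoxy-N-methylmorpholinium chloride 8 (not isolated)
Conditions: NMO (anhydrous, 4 equiv), 4 Å MS, MeCN, rt to 45 °C
Reagents that add atoms: N-methylmorpholine N-oxide C[N+]1([O-])CCOCC1
Why: Amine N-oxide (Ganem-type) oxidation of an activated halide, in which SN2 O-alkylation of NMO by the allylic chloride gives salt 8 and its fragmentation across C–H/O–N releases the 2-substituted acrolein under near-neutral conditions that the epoxy ketone and ester tolerate.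

Step 7
Reactants: 10 3-methylbut-2-en-1-ol (prenol)
Product: 11 tert-butyl 3-methylbut-2-en-1-yl carbonate
Conditions: Boc2O (1.2 equiv), DMAP (10 mol%), CH2Cl2, 0 °C to rt
Reagents that add atoms: di-tert-butyl dicarbonate CC(C)(C)OC(=O)OC(=O)OC(C)(C)C
Why: DMAP-catalysed O-acylation of the primary allylic alcohol gives the mixed tert-butyl carbonate, the ionisable partner for Pd(0) that releases its own base on ionisation.

Step 8 (key step)
Reactants: 9 (1S,3S,4S,6S)-1-methyl-2-oxo-4-(3-oxoprop-1-en-2-yl)-7-oxabicyclo[4.1.0]heptan-3-yl 3-methylbutanoate; 11 tert-butyl 3-methylbut-2-en-1-yl carbonate (1.5 equiv)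
Product: 12 (1S,3S,4S,6S)-1-methyl-4-(6-methyl-3-oxohepta-1,5-dien-2-yl)-2-oxo-7-oxabicyclo[4.1.0]heptan-3-yl 3-methylbutanoate
Conditions: N-(2,6-diisopropylphenyl)thiazolium salt (10 mol%), Pd2(dba)3 (2.5 mol%), dppf (6 mol%), toluene, 40 °C, no added base
Reagents that add atoms: none
Why: Proposed new method: the thiazol-2-ylidene adds to the aldehyde of 9 to give a Breslow enaminol (an acyl anion equivalent; thiazolium carbenes favour this reactivity over homoenolate reactivity of enals), while Pd(0)/dppf ionises 11 to a 1,1-dimethyl-π-allyl-Pd cation, CO2 and tert-butoxide (the only base, which regenerates the carbene; tert-butanol is too poor a nucleophile for redox esterification), and the soft, bulky enaminol carbon attacks the unhindered CH2 terminus of the π-allyl to forge the C(=O)–CH2 bond before the carbene is expelled, so no stereocentre is made or touched; the closest known reaction type is the synergistic thiazolium-NHC/Pd-bisphosphine allylic acylation of aldehyde acyl anions with allylic carbonates (an acyl-anion Tsuji–Trost reaction), extended here from aryl aldehydes to a 2-substituted acrolein.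

Step 9
Reactants: 12 (1S,3S,4S,6S)-1-methyl-4-(6-methyl-3-oxohepta-1,5-dien-2-yl)-2-oxo-7-oxabicyclo[4.1.0]heptan-3-yl 3-methylbutanoate
Product: 13 (1S,3S,4S,6S)-4-[(4E)-6-hydroperoxy-6-methyl-3-oxohepta-1,4-dien-2-yl]-1-methyl-2-oxo-7-oxabicyclo[4.1.0]heptan-3-yl 3-methylbutanoate (CNP0241468.1)
Conditions: O2, tetraphenylporphyrin (1 mol%), white LED, CH2Cl2, −20 °C
Reagents that add atoms: dioxygen O=O
Why: Schenck ene reaction, in which singlet oxygen attacks only the electron-rich trisubstituted prenyl alkene (the enone methylene is electron-poor), abstracts a hydrogen of the doubly activated C(=O)CH2 group on the more substituted side of the alkene (cis effect) and bonds to the CMe2 carbon, moving the alkene into conjugation as the E isomer and leaving the tertiary hydroperoxide without creating a stereocentre.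

## Compound list

1 | (R)-(−)-carvone | C=C(C)[C@@H]1CC=C(C)C(=O)C1 | starting material
2 | 3-methylbutanoic acid (isovaleric acid) | CC(C)CC(=O)O | starting material
3 | (1S,6S)-3-methyl-2-oxo-6-(prop-1-en-2-yl)cyclohex-3-en-1-yl 3-methylbutanoate | C=C(C)[C@@H]1CC=C(C)C(=O)[C@H]1OC(=O)CC(C)C | intermediate
4 | (1S,2S,6S)-2-hydroxy-3-methyl-6-(prop-1-en-2-yl)cyclohex-3-en-1-yl 3-methylbutanoate | C=C(C)[C@@H]1CC=C(C)[C@H](O)[C@H]1OC(=O)CC(C)C | intermediate
5 | (1R,2R,3S,4S,6S)-2-hydroxy-1-methyl-4-(prop-1-en-2-yl)-7-oxabicyclo[4.1.0]heptan-3-yl 3-methylbutanoate | C=C(C)[C@@H]1C[C@@H]2O[C@]2(C)[C@H](O)[C@H]1OC(=O)CC(C)C | intermediate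
6 | (1S,3S,4S,6S)-1-methyl-2-oxo-4-(prop-1-en-2-yl)-7-oxabicyclo[4.1.0]heptan-3-yl 3-methylbutanoate | C=C(C)[C@@H]1C[C@@H]2O[C@]2(C)C(=O)[C@H]1OC(=O)CC(C)C | intermediate
7 | (1S,3S,4S,6S)-4-(3-chloroprop-1-en-2-yl)-1-methyl-2-oxo-7-oxabicyclo[4.1.0]heptan-3-yl 3-methylbutanoate | C=C(CCl)[C@@H]1C[C@@H]2O[C@]2(C)C(=O)[C@H]1OC(=O)CC(C)C | intermediate
8 | N-alkoxy-N-methylmorpholinium chloride formed by O-alkylation of NMO with 7 (4-methyl-4-[2-(ring)prop-2-en-1-yloxy]morpholin-4-ium chloride) | C=C(CO[N+]3(C)CCOCC3)[C@@H]1C[C@@H]2O[C@]2(C)C(=O)[C@H]1OC(=O)CC(C)C.[Cl-] | intermediate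
9 | (1S,3S,4S,6S)-1-methyl-2-oxo-4-(3-oxoprop-1-en-2-yl)-7-oxabicyclo[4.1.0]heptan-3-yl 3-methylbutanoate | C=C(C=O)[C@@H]1C[C@@H]2O[C@]2(C)C(=O)[C@H]1OC(=O)CC(C)C | intermediate
10 | 3-methylbut-2-en-1-ol (prenol) | CC(C)=CCO | starting material
11 | tert-butyl 3-methylbut-2-en-1-yl carbonate | CC(C)=CCOC(=O)OC(C)(C)C | intermediate
12 | (1S,3S,4S,6S)-1-methyl-4-(6-methyl-3-oxohepta-1,5-dien-2-yl)-2-oxo-7-oxabicyclo[4.1.0]heptan-3-yl 3-methylbutanoate | C=C(C(=O)CC=C(C)C)[C@@H]1C[C@@H]2O[C@]2(C)C(=O)[C@H]1OC(=O)CC(C)C | intermediate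
13 | (1S,3S,4S,6S)-4-[(4E)-6-hydroperoxy-6-methyl-3-oxohepta-1,4-dien-2-yl]-1-methyl-2-oxo-7-oxabicyclo[4.1.0]heptan-3-yl 3-methylbutanoate | C=C(C(=O)/C=C/C(C)(C)OO)[C@@H]1C[C@@H]2O[C@]2(C)C(=O)[C@H]1OC(=O)CC(C)C | target

## Step count and risks

Total step count: 9 (steps 1–6, 8 and 9 on the main line, plus step 7 for carbonate 11).
Longest linear sequence: 8 steps (1 → 3 → 4 → 5 → 6 → 7 → 9 → 12 → 13).

Three steps most likely to fail:

**Step 8 (acyl-anion prenylation).** This is the least precedented step. The Breslow intermediate of the enal may react as a homoenolate, add to a second molecule of 9 (Stetter or benzoin), or close onto the ring ketone in an intramolecular crossed benzoin. The base formed in situ may also move the new β,γ-alkene of 12 into conjugation, and Pd(0) may isomerise the epoxy ketone. The fallback keeps the acyl-anion logic but uses a nitronate at the alkyl-halide oxidation level. It sets out from allyl chloride 7 and comes back at 12. Treating 7 with NaNO2 in DMF (phloroglucinol, rt) gives the allylic nitro compound (1S,3S,4S,6S)-1-methyl-4-(3-nitroprop-1-en-2-yl)-2-oxo-7-oxabicyclo[4.1.0]heptan-3-yl 3-methylbutanoate F1. Neutral Tsuji–Trost C-allylation of its nitronate with carbonate 11 (Pd(PPh3)4 5 mol%, THF, rt; tert-butoxide from 11 is the base, attack at the CH2 terminus) gives (1S,3S,4S,6S)-1-methyl-4-(6-methyl-3-nitrohepta-1,5-dien-2-yl)-2-oxo-7-oxabicyclo[4.1.0]heptan-3-yl 3-methylbutanoate F2 as a mixture of nitro epimers. An aerobic Nef reaction (DABCO, O2, MeCN, rt) then converts the nitro-bearing carbon into the ketone of 12.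

**Step 9 (Schenck ene).** Abstraction of a methyl hydrogen would give the secondary hydroperoxide with a terminal isopropenyl group in place of 13, and 12 may isomerise on handling. The fallback changes the mechanism to a radical-chain autoxidation with triplet oxygen. It sets out from 12 and comes back at 13 without any new compound, using N-hydroxyphthalimide (10 mol%), a low-temperature azo initiator, O2 (1 atm) and MeCN at 30 °C. The phthalimide N-oxyl radical abstracts the weakest C–H (the C(=O)CH2 next to the prenyl alkene). Oxygen adds reversibly to the delocalised radical and settles at the tertiary terminus, giving the conjugated E hydroperoxide, as in the autoxidation of Δ5-3-keto steroids to 6-hydroperoxy-Δ4-3-ketones.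

**Step 1 (Mn(III) α′-acyloxylation).** The trans:cis ratio may be modest and acetate may be transferred in place of isovalerate. The fallback replaces radical ligand transfer by enolate hydroxylation and acylation. It sets out from 1 and comes back at 3. The kinetic lithium enolate of 1 (LDA, THF, −78 °C) is oxidised with 2-(phenylsulfonyl)-3-phenyloxaziridine anti to the isopropenyl group to give (5S,6S)-6-hydroxy-2-methyl-5-(prop-1-en-2-yl)cyclohex-2-en-1-one F3. This is acylated at once with isovaleryl chloride, pyridine and DMAP (CH2Cl2, 0 °C) to give 3.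

## Further compounds

F1 | step 8 | (1S,3S,4S,6S)-1-methyl-4-(3-nitroprop-1-en-2-yl)-2-oxo-7-oxabicyclo[4.1.0]heptan-3-yl 3-methylbutanoate | C=C(C[N+](=O)[O-])[C@@H]1C[C@@H]2O[C@]2(C)C(=O)[C@H]1OC(=O)CC(C)C
F2 | step 8 | (1S,3S,4S,6S)-1-methyl-4-(6-methyl-3-nitrohepta-1,5-dien-2-yl)-2-oxo-7-oxabicyclo[4.1.0]heptan-3-yl 3-methylbutanoate (mixture of epimers at the nitro carbon) | C=C(C(CC=C(C)C)[N+](=O)[O-])[C@@H]1C[C@@H]2O[C@]2(C)C(=O)[C@H]1OC(=O)CC(C)C
F0 | step 9 | none | none
F3 | step 1 | (5S,6S)-6-hydroxy-2-methyl-5-(prop-1-en-2-yl)cyclohex-2-en-1-one | C=C(C)[C@@H]1CC=C(C)C(=O)[C@H]1O
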